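**Retrosynthetic overview**
1. Petrosin A ⇐ bis(2-nitroquinolizidine) macrocycle 24 (Nef reaction unveils both C2 ketones, base equilibration sets C1 and C3) ⇐ bis-lactam 22 (borane).
2. 22 ⇐ meso macrocyclic bis(azido cyclopentanone) 21 by a twofold intramolecular Schmidt reaction: each cyclopentanone C6–C7–C8–C9–C9a (C6 = carbonyl) takes up N5 between C6 and C9a and becomes ring B, while the chain C1–C2–C3–C4 closes ring A.
3. Enabling feature: N5 lies between C6 and C9a, and C9a is tied back to N5 through the four carbons C1–C4 of ring A. Ring B without N5 is therefore a 2,3-disubstituted cyclopentanone with an azide tether on its α-carbon; C2 is carried as a nitro group.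
4. 21 ⇐ 16-membered meso bis(alkylidenecyclopentanone) 16 + 2-methyl-3-nitropropan-1-ol (nitro-Michael, then OH → N3); 16 ⇐ silicon-bridged pair of enantiomeric enol silanes 13 by a double Mukaiyama aldol onto their own acetals, then loss of methanol.
5. Ring order: two cyclopentanones (C9 and C9′ from ligand-controlled copper-catalysed conjugate additions to cyclopentenone) → 16-membered carbocycle → rings A/A′ closed and rings B/B′ expanded (5 → 6) together in the key step.

Key step: step 11

Locants: quinolizidine numbering (N5; C1 bears the linker, C2 the carbonyl, C3 the methyl, then C4, C6–C9, C9a) is used for the carbocyclic precursors as well; primes mark the second unit.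

Assumption 1: the target configuration at C1/C1′ and C3/C3′ (both α to the C2 ketone) is taken to be the thermodynamic one for a trans-fused quinolizidin-2-one with an equatorial C9 chain (C3 methyl equatorial, C1 chain axial, which avoids the peri clash with the C9 chain). These centres and C2 are therefore carried as epimer mixtures in 19–25 (written without configuration) and are set in step 13.

Assumption 2: the sense of induction of the ferrocenyl diphosphine in step 3 is assumed; if it is the opposite, the two ligand enantiomers simply change places between steps 3 and 4, with no consequence because 13 is meso.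

Step 1
Reactants: 1 6-bromohexan-1-ol
Product: 3 6-bromo-1,1-dimethoxyhexane, via 6-bromohexanal 2 (not isolated)
Conditions: TEMPO (10 mol %), PhI(OAc)2, CH2Cl2, rt; then HC(OMe)3, MeOH, TsOH·H2O (5 mol %), rt
Reagents that add atoms: trimethyl orthoformate, COC(OC)OC
Why: TEMPO-catalysed oxidation with a hypervalent iodine co-oxidant should stop at the aldehyde, and acid-catalysed acetalisation with the orthoformate then masks it for the organomagnesium chemistry; no stereocentre is formed.

Step 2
Reactants: 3 6-bromo-1,1-dimethoxyhexane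
Product: 4 (6,6-dimethoxyhexyl)magnesium bromide (titrated Et2O stock solution, divided between steps 3 and 4)
Conditions: Mg turnings (I2-activated), Et2O, reflux; titration
Reagents that add atoms: magnesium, [Mg]
Why: insertion of magnesium into a primary alkyl bromide (Grignard reagent formation), to which the remote dimethyl acetal is inert; no stereocentre is formed.

Step 3
Reactants: 4 (6,6-dimethoxyhexyl)magnesium bromide; 5 cyclopent-2-en-1-one
Product: 7 trimethyl{[(3S)-3-(6,6-dimethoxyhexyl)cyclopent-1-en-1-yl]oxy}silane, via magnesium enolate 6 (not isolated)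
Conditions: 4 (Et2O solution) added to 5, CuBr·SMe2 (5 mol %), (S)-1-[(Rp)-2-(diphenylphosphino)ferrocenyl]ethyldicyclohexylphosphine (6 mol %), t-BuOMe, −75 °C; then TMSCl, Et3N, HMPA, −75 °C → rt
Reagents that add atoms: chlorotrimethylsilane, C[Si](C)(C)Cl
Why: copper-catalysed asymmetric conjugate addition of a Grignard reagent to a cyclic enone, in which the chiral diphosphine selects the enone face and so sets C9 as (S), followed by O-silylation of the magnesium enolate, which keeps the enol double bond regiodefined between C6 and C9a.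

Step 4
Reactants: 4 (6,6-dimethoxyhexyl)magnesium bromide; 5 cyclopent-2-en-1-one
Product: 9 trimethyl{[(3R)-3-(6,6-dimethoxyhexyl)cyclopent-1-en-1-yl]oxy}silane, via magnesium enolate 8 (not isolated)
Conditions: 4 (Et2O solution) added to 5, CuBr·SMe2 (5 mol %), (R)-1-[(Sp)-2-(diphenylphosphino)ferrocenyl]ethyldicyclohexylphosphine (6 mol %), t-BuOMe, −75 °C; then TMSCl, Et3N, HMPA, −75 °C → rt
Reagents that add atoms: chlorotrimethylsilane, C[Si](C)(C)Cl
Why: the same asymmetric conjugate addition and enolate silylation with the mirror-image ligand, so that C9′ is set as (R) by reagent control.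

Step 5
Reactants: 7 (3S)-trimethylsilyl enol ether; 9 (3R)-trimethylsilyl enol ether
Product: 13 dimethyl{[(3S)-3-(6,6-dimethoxyhexyl)cyclopent-1-en-1-yl]oxy}{[(3R)-3-(6,6-dimethoxyhexyl)cyclopent-1-en-1-yl]oxy}silane (meso), via lithium enolate 10 (not isolated), via chlorosilyl enol ether 11 (not isolated), via lithium enolate 12 (not isolated)
Conditions: 7, MeLi, THF, 0 °C; added to Me2SiCl2 (10 equiv), THF, −78 °C → rt; volatiles removed in vacuo; then 12 (from 9, MeLi, THF, 0 °C), THF, −78 °C → rt; used crude
Reagents that add atoms: dichlorodimethylsilane, C[Si](C)(Cl)Cl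
Why: MeLi cleavage of a trimethylsilyl enol ether gives the lithium enolate without loss of regiochemistry, and stepwise O-silylation of two enolates with a dichlorodialkylsilane is the established route to unsymmetrical silyl bis-enol ethers; adding the (S)-enolate to excess silane first and the (R)-enolate second should pair the two antipodes in one meso molecule, and no stereocentre is touched.

Step 6
Reactants: 13 meso silicon-bridged bis-enol ether
Product: 15 meso 16-membered bis(β-methoxy ketone) (9S,9aS,9′R,9a′R; C1/C1′ epimers), via seco mono-aldol enol silane 14 (not isolated)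
Conditions: 13 added by syringe pump to TMSOTf (0.3 equiv), 2,6-di-tert-butyl-4-methylpyridine (5 mol %), CH2Cl2 (1 mM final), −78 → −40 °C; Et3N quench
Reagents that add atoms: none
Why: Proposed new method: TMSOTf ionises one dimethyl acetal to an oxocarbenium ion, which is captured by the enol silane of the other cyclopentene through a 14-membered, bridge-bound transition state (reaction of an enol silane with its own chain would need an 8-membered ring); the silyl triflate released at the bridge silicon then ionises the second acetal, the remaining enol silane closes the 16-membered carbocycle, and silicon leaves as Me2Si(OMe)2; the closest known reactions are the TMSOTf-catalysed Mukaiyama aldol addition of silyl enol ethers to acetals and the use of silicon-tethered unsymmetrical bis-enol ethers for ketone cross-coupling; the temporary O–Si–O bridge guarantees that an (S)-unit reacts with an (R)-unit head to tail, and attack anti to the C9 chain should give the trans C9/C9a relation.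

Step 7
Reactants: 15 meso bis(β-methoxy ketone)
Product: 16 meso (9S,9′R)-(E,E)-16-membered bis(2-alkylidenecyclopentanone)
Conditions: DBU, toluene, 60 °C
Reagents that add atoms: none
Why: base-mediated E1cB loss of methanol from a β-methoxy ketone should give the conjugated enone with the thermodynamic (E)-alkylidene geometry; C9–H and C9′–H are only vinylogously acidic and should not be removed by an amidine base at this temperature, so both stereocentres stay intact.

Step 8
Reactants: 17 3-bromo-2-methylpropan-1-ol (racemic)
Product: 18 2-methyl-3-nitropropan-1-ol (racemic)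
Conditions: NaNO2, phloroglucinol, DMSO, rt
Reagents that add atoms: sodium nitrite, [Na+].[O-]N=O
Why: SN2 displacement of a primary bromide by nitrite (Kornblum nitroalkane synthesis), with phloroglucinol removing the nitrite ester formed by O-attack; the stereocentre is not involved.

Step 9
Reactants: 16 meso bis-enone; 18 2-methyl-3-nitropropan-1-ol
Product: 19 meso-series bis(γ-nitro ketone) diol (each C1 carries CH(NO2)–CH(CH3)–CH2OH; 9S,9aS,9′R,9a′R)
Conditions: 18 (6 equiv), DBU, MeCN, rt → 45 °C
Reagents that add atoms: none
Why: amidine-catalysed Michael addition of a nitronate to a 2-alkylidenecyclopentanone, a standard route to γ-nitro ketones; the enolate is protonated, and equilibrated by DBU, to the 2,3-trans cyclopentanone, so C9a ends trans to the C9 chain, whereas C1, C2 and C3 form as epimer mixtures that step 13 corrects.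

Step 10
Reactants: 19 bis(γ-nitro ketone) diol
Product: 21 bis-azide (CH2OH → CH2N3 at C4 and C4′), via bis-mesylate 20 (not isolated)
Conditions: MsCl, Et3N, CH2Cl2, −20 °C; then NaN3, DMF, 50 °C
Reagents that add atoms: sodium azide, [Na+].[N-]=[N+]=[N-]
Why: mesylation of the primary alcohols and SN2 displacement by azide; Et3N at −20 °C deprotonates the secondary nitroalkane only slowly and azide is far too weak a base to form the nitronate, so the γ-nitro mesylate should not close to a cyclic nitronate, and no stereocentre is touched.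

Step 11
Reactants: 21 meso-series macrocyclic bis(azido cyclopentanone)
Product: 22 bis-lactam (2,2′-dinitro-6,6′-dioxo bis-quinolizidine macrocycle; 9S,9aS,9′R,9a′R)
Conditions: 21 added slowly to TiCl4 (6 equiv), CH2Cl2, 0 °C → rt
Reagents that add atoms: none
Why: TiCl4 activates each C6 ketone, the alkylated nitrogen of the C4 azide adds to it to give a seven-membered azidohydrin, and the C6–C9a bond migrates from carbon to nitrogen as N2 leaves; this is the intramolecular Schmidt reaction of an alkyl azide with a ketone, the closest precedent being the TiCl4-promoted conversion of 2-(4-azidobutyl)cycloalkanones into fused bicyclic lactams. Ring A (N5, C4, C3, C2, C1, C9a) closes in two stages, 7-exo-trig addition of nitrogen to the C6 carbonyl and then the 1,2-shift of C9a from C6 to that nitrogen, and the same shift expands the cyclopentanone C6–C7–C8–C9–C9a to the six-membered lactam ring B by placing N5 between C6 and C9a. No new stereocentre is formed: C9a migrates with retention, so the trans C9/C9a relation fixed in step 9 becomes the trans H9/H9a relation of the quinolizidine, and C9 is untouched. The selectivity needed is migration of C9a rather than C7 (fused rather than bridged lactam); it is secured because the tether holds the departing N2 anti to the in-ring C6–C9a bond in the less strained azidohydrin conformer and because C9a is the more substituted, better migrating carbon. The C2 nitro group keeps the second carbonyl masked, so no 1,4-diketone side reactions can compete, and the two units, insulated by the pentamethylene linkers, should react independently in one flask.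

Step 12
Reactants: 22 bis-lactam
Product: 24 2,2′-dinitro bis-quinolizidine macrocycle (9S,9aS,9′R,9a′R), via bis(amine–borane) adduct 23 (not isolated)
Conditions: BH3·SMe2, THF, 65 °C; then MeOH, HCl, 65 °C; NaOH work-up
Reagents that add atoms: none
Why: borane reduces tertiary lactams to amines through the amine–borane adduct, which acidic methanolysis breaks up, and it does not reduce aliphatic nitro groups; no stereocentre is touched.

Step 13
Reactants: 24 2,2′-dinitro bis-quinolizidine macrocycle
Product: 26 petrosin A (1R,3R,9S,9aS,1′S,3′S,9′R,9a′R), via diketone epimer mixture 25 (not isolated)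
Conditions: NaOMe, MeOH, 0 °C; then aqueous TiCl3, NH4OAc, rt; then K2CO3, MeOH, 50 °C
Reagents that add atoms: water, O
Why: the titanium trichloride variant of the Nef reaction (nitronate reduced to the imine, then hydrolysed) should unveil both C2 ketones under near-neutral conditions that spare the tertiary amines, and carbonate then equilibrates the α-centres through the enolates and reversible β-amino ketone opening to the most stable array (trans-fused, C3 methyl equatorial, C1 chain axial and clear of the equatorial C9 chain), which sets C1, C3, C1′ and C3′ as in the target while C9 is not epimerisable and C9a already has the favoured configuration.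

**Compound list**
1 | 6-bromohexan-1-ol | OCCCCCCBr | starting material
2 | 6-bromohexanal | O=CCCCCCBr | intermediate
3 | 6-bromo-1,1-dimethoxyhexane | COC(OC)CCCCCBr | intermediate
4 | (6,6-dimethoxyhexyl)magnesium bromide | COC(OC)CCCCC[Mg]Br | intermediate
5 | cyclopent-2-en-1-one | O=C1C=CCC1 | starting material
6 | bromomagnesium (3S)-3-(6,6-dimethoxyhexyl)cyclopent-1-en-1-olate | Br[Mg]OC1=C[C@@H](CCCCCC(OC)OC)CC1 | intermediate
7 | trimethyl{[(3S)-3-(6,6-dimethoxyhexyl)cyclopent-1-en-1-yl]oxy}silane | C[Si](C)(C)OC1=C[C@@H](CCCCCC(OC)OC)CC1 | intermediate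
8 | bromomagnesium (3R)-3-(6,6-dimethoxyhexyl)cyclopent-1-en-1-olate | Br[Mg]OC1=C[C@H](CCCCCC(OC)OC)CC1 | intermediate
9 | trimethyl{[(3R)-3-(6,6-dimethoxyhexyl)cyclopent-1-en-1-yl]oxy}silane | C[Si](C)(C)OC1=C[C@H](CCCCCC(OC)OC)CC1 | intermediate
10 | lithium (3S)-3-(6,6-dimethoxyhexyl)cyclopent-1-en-1-olate | [Li]OC1=C[C@@H](CCCCCC(OC)OC)CC1 | intermediate
11 | chloro{[(3S)-3-(6,6-dimethoxyhexyl)cyclopent-1-en-1-yl]oxy}dimethylsilane | C[Si](C)(Cl)OC1=C[C@@H](CCCCCC(OC)OC)CC1 | intermediate
12 | lithium (3R)-3-(6,6-dimethoxyhexyl)cyclopent-1-en-1-olate | [Li]OC1=C[C@H](CCCCCC(OC)OC)CC1 | intermediate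
13 | dimethyl{[(3S)-3-(6,6-dimethoxyhexyl)cyclopent-1-en-1-yl]oxy}{[(3R)-3-(6,6-dimethoxyhexyl)cyclopent-1-en-1-yl]oxy}silane (meso) | C[Si](C)(OC1=C[C@@H](CCCCCC(OC)OC)CC1)OC1=C[C@H](CCCCCC(OC)OC)CC1 | intermediate
14 | seco mono-aldol: methoxydimethylsilyl enol ether of the (S)-unit whose former acetal carbon (now CH–OMe, C1′) is bonded to C9a′ of the (9′R,9a′R)-cyclopentanone, which still carries its acetal chain (racemic, one enantiomer drawn; C1′ epimers) | CO[Si](C)(C)OC1=C[C@@H](CCCCCC(OC)[C@@H]2C(=O)CC[C@H]2CCCCCC(OC)OC)CC1 | intermediate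
15 | meso 16-membered bis(β-methoxy ketone): ring C9–(CH2)5–C1′H(OMe)–C9a′–C9′–(CH2)5–C1H(OMe)–C9a, each C9a–C9 pair being C2–C3 of a cyclopentanone (C6, C6′ carbonyls); 9S,9aS,9′R,9a′R, trans; C1/C1′ epimers | C1CCCC(OC)[C@@H]2C(=O)CC[C@H]2CCCCCC(OC)[C@H]2C(=O)CC[C@@H]2C1 | intermediate
16 | meso (9S,9′R)-(E,E)-16-membered bis(2-alkylidenecyclopentanone) (C9a=C1 and C9a′=C1′) | C1CCC/C=C2/C(=O)CC[C@H]2CCCCC/C=C2/C(=O)CC[C@@H]2C1 | intermediate
17 | 3-bromo-2-methylpropan-1-ol (racemic) | OCC(C)CBr | starting material
18 | 2-methyl-3-nitropropan-1-ol (racemic) | OCC(C)C[N+](=O)[O-] | intermediate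
19 | macrocyclic bis(γ-nitro ketone) diol, C1 and C1′ each bearing CH(NO2)CH(CH3)CH2OH; 9S,9aS,9′R,9a′R; C1–C3 epimers | C1CCCC(C(C(C)CO)[N+](=O)[O-])[C@@H]2C(=O)CC[C@H]2CCCCCC(C(C(C)CO)[N+](=O)[O-])[C@H]2C(=O)CC[C@@H]2C1 | intermediate
20 | bis-mesylate of 19 | C1CCCC(C(C(C)COS(C)(=O)=O)[N+](=O)[O-])[C@@H]2C(=O)CC[C@H]2CCCCCC(C(C(C)COS(C)(=O)=O)[N+](=O)[O-])[C@H]2C(=O)CC[C@@H]2C1 | intermediate
21 | macrocyclic bis(azido nitro cyclopentanone) (C4 and C4′ azides); 9S,9aS,9′R,9a′R | C1CCCC(C(C(C)CN=[N+]=[N-])[N+](=O)[O-])[C@@H]2C(=O)CC[C@H]2CCCCCC(C(C(C)CN=[N+]=[N-])[N+](=O)[O-])[C@H]2C(=O)CC[C@@H]2C1 | intermediate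
22 | bis-lactam: 2,2′-dinitro-6,6′-dioxo bis-quinolizidine macrocycle; 9S,9aS,9′R,9a′R | C1CCCC2C([N+](=O)[O-])C(C)CN3C(=O)CC[C@H]([C@H]23)CCCCCC2C([N+](=O)[O-])C(C)CN3C(=O)CC[C@@H]([C@@H]23)C1 | intermediate
23 | bis(amine–borane) adduct of 24 | C1CCCC2C([N+](=O)[O-])C(C)C[N+]3([BH3-])CCC[C@H]([C@H]23)CCCCCC2C([N+](=O)[O-])C(C)C[N+]3([BH3-])CCC[C@@H]([C@@H]23)C1 | intermediate
24 | 2,2′-dinitro bis-quinolizidine macrocycle (petrosin A skeleton with CH–NO2 in place of each C2 ketone); 9S,9aS,9′R,9a′R | C1CCCC2C([N+](=O)[O-])C(C)CN3CCC[C@H]([C@H]23)CCCCCC2C([N+](=O)[O-])C(C)CN3CCC[C@@H]([C@@H]23)C1 | intermediate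
25 | petrosin A as a mixture of C1, C3, C1′, C3′ epimers; 9S,9aS,9′R,9a′R | C1CCCC2C(=O)C(C)CN3CCC[C@H]([C@H]23)CCCCCC2C(=O)C(C)CN3CCC[C@@H]([C@@H]23)C1 | intermediate
26 | petrosin A, (1R,3R,9S,9aS,1′S,3′S,9′R,9a′R), meso | C[C@@H]1CN2CCC[C@@H]3CCCCC[C@@H]4C(=O)[C@@H](C)CN5CCC[C@@H](CCCCC[C@@H](C1=O)[C@H]32)[C@H]45 | target

**Totals**
Total step count: 13. Longest linear sequence: 11 steps (1, 2, 3, 5, 6, 7, 9, 10, 11, 12, 13); steps 4 and 8 are side branches.

**Steps most likely to fail**

Step 6 (carries the label). What may go wrong: intermolecular aldol oligomerisation outruns the bridge-guided first C–C bond formation, or the O–Si–O bridge is cleaved by adventitious triflic acid before either aldol, so that the (S)/(R) pairing is lost. The fallback uses known chemistry, sets out from 9 and 5 and comes back at 16; the pairing is made by functional-group complementarity instead of a tether. Compound 9 is brominated with NBS (THF, 0 °C) to the α-bromo ketone (3R)-2-bromo-3-(6,6-dimethoxyhexyl)cyclopentan-1-one F1. In parallel, 5 is treated with hept-6-enylmagnesium bromide under the conditions of step 3 to give the alkene-terminated enol silane trimethyl{[(3S)-3-(hept-6-en-1-yl)cyclopent-1-en-1-yl]oxy}silane F2. Because F2 has no acetal and F1 no enol silane, a TMSOTf-catalysed Mukaiyama aldol (CH2Cl2, −78 °C) can only give the cross product, the linear β-methoxy ketone F3. Ozonolysis (O3, CH2Cl2/MeOH, −78 °C; Me2S) gives the aldehyde F4. SmI2 (THF, −78 °C, high dilution) then converts the α-bromo ketone into the regiodefined samarium enolate, which closes the 16-membered ring in an intramolecular Reformatsky-type aldol to the macrocyclic hydroxy methoxy diketone F5. MsCl/Et3N followed by DBU removes water and methanol and gives 16.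

Step 11 (key step). What may go wrong: the seven-membered azidohydrin forms too slowly in the macrocycle, so that acid-induced azide decomposition or migration of C7 (bridged lactam) takes over. The fallback sets out from 19 and comes back at 24; it keeps the ring expansion but uses a Beckmann rearrangement and closes ring A by N-alkylation. An Appel reaction (PPh3, CCl4) turns the primary alcohols of 19 into the bis-chloride F6. NH2OH·HCl/NaOAc (EtOH) gives the bis-oxime F7, with the hydroxyl anti to the more substituted C9a. A Beckmann rearrangement (cyanuric chloride, catalytic ZnCl2, MeCN, reflux) migrates C9a and gives the bis(NH-lactam) F8. BH3·SMe2 (THF, 65 °C; MeOH/HCl) reduces the lactams to the bis(secondary amine) F9, which on warming with NaI/NaHCO3 in MeCN closes rings A and A′ by 6-exo-tet N-alkylation at C4 and gives 24.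

Step 9. What may go wrong: addition of the hindered secondary nitronate to the trisubstituted enone is slow and reverses (retro-Michael) under the amidine base, so conversion stalls. The fallback sets out from 18 and 16 and comes back at 19; it replaces the reversible base-catalysed addition by an irreversible silyl-transfer Michael addition of a preformed nucleophile. Compound 18 is silylated (TMSCl, Et3N, 2.2 equiv, benzene, rt) to the silyl ether/silyl nitronate F10. F10 and 16 are combined with a catalytic fluoride source (tetrabutylammonium difluorotriphenylsilicate, THF, −78 °C → rt), which should give the bis(silyl enol ether) adduct F11; aqueous HCl/THF work-up removes the silyl groups, protonates C9a and gives 19.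

**Further compounds**
F1 | step 6 | (3R)-2-bromo-3-(6,6-dimethoxyhexyl)cyclopentan-1-one | BrC1C(=O)CC[C@H]1CCCCCC(OC)OC
F2 | step 6 | trimethyl{[(3S)-3-(hept-6-en-1-yl)cyclopent-1-en-1-yl]oxy}silane | C[Si](C)(C)OC1=C[C@@H](CCCCCC=C)CC1
F3 | step 6 | linear cross-aldol β-methoxy ketone (alkene terminus on the S-unit, α-bromo ketone on the R-unit) | C=CCCCCC[C@H]1CCC(=O)[C@@H]1C(OC)CCCCC[C@@H]1CCC(=O)C1Br
F4 | step 6 | aldehyde from ozonolysis of F3 | O=CCCCCC[C@H]1CCC(=O)[C@@H]1C(OC)CCCCC[C@@H]1CCC(=O)C1Br
F5 | step 6 | macrocyclic 1′-hydroxy-1-methoxy diketone (9S,9aS,9′R,9a′R) | C1CCCC(O)[C@@H]2C(=O)CC[C@H]2CCCCCC(OC)[C@H]2C(=O)CC[C@@H]2C1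
F6 | step 11 | bis-chloride of 19 (C4 and C4′ chlorides) | C1CCCC(C(C(C)CCl)[N+](=O)[O-])[C@@H]2C(=O)CC[C@H]2CCCCCC(C(C(C)CCl)[N+](=O)[O-])[C@H]2C(=O)CC[C@@H]2C1
F7 | step 11 | bis-oxime of F6 | C1CCCC(C(C(C)CCl)[N+](=O)[O-])[C@@H]2C(=NO)CC[C@H]2CCCCCC(C(C(C)CCl)[N+](=O)[O-])[C@H]2C(=NO)CC[C@@H]2C1
F8 | step 11 | bis(NH δ-lactam) from Beckmann rearrangement | C1CCCC(C(C(C)CCl)[N+](=O)[O-])[C@@H]2NC(=O)CC[C@H]2CCCCCC(C(C(C)CCl)[N+](=O)[O-])[C@H]2NC(=O)CC[C@@H]2C1
F9 | step 11 | bis(piperidine) dichloride (secondary amines) | C1CCCC(C(C(C)CCl)[N+](=O)[O-])[C@@H]2NCCC[C@H]2CCCCCC(C(C(C)CCl)[N+](=O)[O-])[C@H]2NCCC[C@@H]2C1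
F10 | step 9 | trimethylsilyl nitronate of O-trimethylsilyl 18 | C[Si](C)(C)OCC(C)C=[N+]([O-])O[Si](C)(C)C
F11 | step 9 | bis(silyl enol ether) Michael adduct | C1CCCC(C(C(C)CO[Si](C)(C)C)[N+](=O)[O-])C2=C(O[Si](C)(C)C)CC[C@H]2CCCCCC(C(C(C)CO[Si](C)(C)C)[N+](=O)[O-])C2=C(O[Si](C)(C)C)CC[C@@H]2C1
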